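**Retrosynthetic overview**
1. The bond between the bridging CH2 and the aromatic ring is made last, by intermolecular Michael addition of 3-prenylphlorisobutyrophenone to an exo-methylene trione released from a Mannich base of the dearomatised half.
2. The dearomatised half (prenyl trione) comes from its allyl analogue by cross-metathesis, and that from a 3,5-dimethoxy-cyclohexa-2,5-dienone by hydrolysis; the single enantiomer is obtained by chromatography of the racemic dienone on a chiral phase.
3. The dienone comes from a Birch-derived 1,4-diene by bis-allylic oxidation; the quaternary carbon is made by Birch reductive allylation of methyl 2,6-dimethoxy-3-methylbenzoate (from 2,4-dimethoxytoluene by ortho-lithiation).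
4. The aromatic half comes from phloroglucinol by Friedel–Crafts acylation and C-prenylation.
5. No ring is constructed: the left-hand carbocycle is the dearomatised benzene ring of 2,4-dimethoxytoluene, the right-hand ring is that of phloroglucinol.

Assumption: the target is handled in the tautomeric form drawn in its SMILES; its only stereocentre is the quaternary ring carbon, (S) by CIP rules; every intermediate before the resolution step is racemic.

**Step 1**
Reactants: 1 2,4-dimethoxytoluene
Product: 3 methyl 2,6-dimethoxy-3-methylbenzoate, via 2,6-dimethoxy-3-methylphenyllithium 2 (not isolated)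
Conditions: n-BuLi, TMEDA, THF, 0 °C to rt; then ClCO2Me, −78 °C
Reagents that add atoms: methyl chloroformate COC(=O)Cl
Why: Directed ortho-metalation: the ring position flanked by both methoxy groups is lithiated selectively and the hindered aryllithium is acylated only once by the chloroformate.

**Step 2**
Reactants: 3 methyl 2,6-dimethoxy-3-methylbenzoate
Product: 5 rac-methyl 2,6-dimethoxy-3-methyl-1-(prop-2-en-1-yl)cyclohexa-2,5-diene-1-carboxylate, via potassium ester dienolate 4 (not isolated)
Conditions: K, NH3(l), THF, t-BuOH (1 equiv), −78 °C; then allyl bromide, −78 °C to rt; H2O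
Reagents that add atoms: allyl bromide C=CCBr
Why: Birch reduction–alkylation: the ester directs reduction to C1 and C4 while both methoxy groups stay on sp2 carbons, and the dienolate is allylated at C1; the new quaternary carbon forms as a racemate because its two ring arms differ only in a remote methyl group, so the enantiomers are separated in step 8.

**Step 3**
Reactants: 5 rac-methyl 2,6-dimethoxy-3-methyl-1-(prop-2-en-1-yl)cyclohexa-2,5-diene-1-carboxylate
Product: 6 rac-[2,6-dimethoxy-3-methyl-1-(prop-2-en-1-yl)cyclohexa-2,5-dien-1-yl]methanol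
Conditions: LiAlH4, Et2O, 0 °C to rt; H2O, aq NaOH
Reagents that add atoms: none
Why: Hydride reduction of the ester; enol ethers and isolated alkenes are inert to LiAlH4 and the basic work-up avoids enol ether hydrolysis.

**Step 4**
Reactants: 6 rac-[2,6-dimethoxy-3-methyl-1-(prop-2-en-1-yl)cyclohexa-2,5-dien-1-yl]methanol
Product: 7 rac-2,6-dimethoxy-3-methyl-1-(prop-2-en-1-yl)cyclohexa-2,5-diene-1-carbaldehyde
Conditions: Dess–Martin periodinane, pyridine, CH2Cl2, 0 °C to rt
Reagents that add atoms: none
Why: Dess–Martin oxidation of a neopentyl primary alcohol stops at the aldehyde, which has no alpha hydrogen, and pyridine buffers the acetic acid that would hydrolyse the enol ethers.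

**Step 5**
Reactants: 7 rac-2,6-dimethoxy-3-methyl-1-(prop-2-en-1-yl)cyclohexa-2,5-diene-1-carbaldehyde
Product: 8 rac-1-[2,6-dimethoxy-3-methyl-1-(prop-2-en-1-yl)cyclohexa-2,5-dien-1-yl]-2-methylpropan-1-ol (mixture of carbinol epimers)
Conditions: i-PrMgCl, CeCl3, THF, −78 °C; H2O
Reagents that add atoms: isopropylmagnesium chloride CC(C)[Mg]Cl
Why: Organocerium (Imamoto) 1,2-addition suppresses hydride transfer to the hindered non-enolisable aldehyde; the new carbinol centre is uncontrolled and is erased by oxidation in step 6.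

**Step 6**
Reactants: 8 rac-1-[2,6-dimethoxy-3-methyl-1-(prop-2-en-1-yl)cyclohexa-2,5-dien-1-yl]-2-methylpropan-1-ol
Product: 9 rac-1-[2,6-dimethoxy-3-methyl-1-(prop-2-en-1-yl)cyclohexa-2,5-dien-1-yl]-2-methylpropan-1-one
Conditions: Dess–Martin periodinane, pyridine, CH2Cl2, rt
Reagents that add atoms: none
Why: Dess–Martin oxidation of the hindered secondary alcohol to the isopropyl ketone under buffered, non-acidic conditions that spare the enol ethers.

**Step 7**
Reactants: 9 rac-1-[2,6-dimethoxy-3-methyl-1-(prop-2-en-1-yl)cyclohexa-2,5-dien-1-yl]-2-methylpropan-1-one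
Product: 10 rac-3,5-dimethoxy-2-methyl-4-(2-methylpropanoyl)-4-(prop-2-en-1-yl)cyclohexa-2,5-dien-1-one
Conditions: (C5H5NH)2Cr2O7, t-BuOOH, Celite, benzene, rt
Reagents that add atoms: tert-butyl hydroperoxide CC(C)(C)OO
Why: Allylic C–H oxidation mediated by hexavalent chromium with t-BuOOH as terminal oxidant attacks the doubly allylic ring CH2 far faster than any singly allylic position, and the quaternary carbon prevents aromatisation, giving the cross-conjugated dienone.

**Step 8**
Reactants: 10 rac-3,5-dimethoxy-2-methyl-4-(2-methylpropanoyl)-4-(prop-2-en-1-yl)cyclohexa-2,5-dien-1-one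
Product: 11 (4R)-3,5-dimethoxy-2-methyl-4-(2-methylpropanoyl)-4-(prop-2-en-1-yl)cyclohexa-2,5-dien-1-one
Conditions: preparative SFC on amylose tris(3,5-dimethylphenylcarbamate) phase, CO2/i-PrOH, 35 °C
Reagents that add atoms: none
Why: Resolution by chromatography on a chiral stationary phase: the enantiomers differ in which ring arm carries the methyl group, the (4R) enantiomer (assigned by X-ray or ECD) is kept, and the quaternary centre cannot epimerise afterwards.

**Step 9**
Reactants: 11 (4R)-3,5-dimethoxy-2-methyl-4-(2-methylpropanoyl)-4-(prop-2-en-1-yl)cyclohexa-2,5-dien-1-one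
Product: 12 (4R)-3,5-dihydroxy-2-methyl-4-(2-methylpropanoyl)-4-(prop-2-en-1-yl)cyclohexa-2,5-dien-1-one
Conditions: 3 M aq HCl, 1,4-dioxane, 60 °C
Reagents that add atoms: water O
Why: Acid hydrolysis of both vinylogous methyl esters by addition of water and loss of methanol gives the doubly enolised trione; the terminal allyl group is not protonated under these conditions (the reason allyl, not prenyl, is carried to this point) and the quaternary centre is untouched.

**Step 10**
Reactants: 12 (4R)-3,5-dihydroxy-2-methyl-4-(2-methylpropanoyl)-4-(prop-2-en-1-yl)cyclohexa-2,5-dien-1-one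
Product: 13 (4R)-3,5-dihydroxy-2-methyl-4-(3-methylbut-2-en-1-yl)-4-(2-methylpropanoyl)cyclohexa-2,5-dien-1-one
Conditions: 2-methylbut-2-ene (excess), second-generation Grubbs catalyst (H2IMes)(PCy3)Cl2Ru=CHPh (5 mol%), CH2Cl2, 40 °C
Reagents that add atoms: 2-methylbut-2-ene CC=C(C)C
Why: Olefin cross-metathesis of the terminal alkene with 2-methylbut-2-ene converts allyl into prenyl with loss of propene; the ruthenium carbene tolerates the acidic enols and does not touch the ring double bonds or the stereocentre.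

**Step 11**
Reactants: 13 (4R)-3,5-dihydroxy-2-methyl-4-(3-methylbut-2-en-1-yl)-4-(2-methylpropanoyl)cyclohexa-2,5-dien-1-one
Product: 14 (4S)-2-[(dimethylamino)methyl]-3,5-dihydroxy-6-methyl-4-(3-methylbut-2-en-1-yl)-4-(2-methylpropanoyl)cyclohexa-2,5-dien-1-one hydroiodide
Conditions: [Me2N=CH2]I (Eschenmoser's salt), CH2Cl2, rt
Reagents that add atoms: Eschenmoser's salt C[N+](C)=C.[I-]
Why: Mannich reaction: the only C–H carbon of the vinylogous acid attacks the iminium ion and the product is kept as its ammonium salt so that it cannot eliminate prematurely; the descriptor changes from R to S only because the CIP ranking of the two ring arms changes.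

**Step 12**
Reactants: 15 phloroglucinol
Product: 16 2-methyl-1-(2,4,6-trihydroxyphenyl)propan-1-one
Conditions: isobutyryl chloride, AlCl3, CH2Cl2/PhNO2, 0 °C to rt; aq HCl
Reagents that add atoms: isobutyryl chloride CC(C)C(=O)Cl
Why: Friedel–Crafts acylation of the very electron-rich phloroglucinol stops after one acylation because the acyl group deactivates the ring.

**Step 13**
Reactants: 16 2-methyl-1-(2,4,6-trihydroxyphenyl)propan-1-one
Product: 17 2-methyl-1-[2,4,6-trihydroxy-3-(3-methylbut-2-en-1-yl)phenyl]propan-1-one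
Conditions: prenyl bromide (1 equiv), 10% aq KOH, 0 °C
Reagents that add atoms: prenyl bromide CC(C)=CCBr
Why: C-alkylation of the ambident phloroglucinolate, favoured over O-alkylation in water, gives the mono-C-prenyl compound, which is separated from some diprenylated material.

**Step 14**
Reactants: 14 (4S)-2-[(dimethylamino)methyl]-3,5-dihydroxy-6-methyl-4-(3-methylbut-2-en-1-yl)-4-(2-methylpropanoyl)cyclohexa-2,5-dien-1-one hydroiodide; 17 2-methyl-1-[2,4,6-trihydroxy-3-(3-methylbut-2-en-1-yl)phenyl]propan-1-one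
Product: 19 (4S)-3,5-dihydroxy-6-methyl-4-(3-methylbut-2-en-1-yl)-4-(2-methylpropanoyl)-2-{[2,4,6-trihydroxy-3-(3-methylbut-2-en-1-yl)-5-(2-methylpropanoyl)phenyl]methyl}cyclohexa-2,5-dien-1-one, via exo-methylene trione 18 (not isolated)
Conditions: CH3CO2Na, MeCN, 60 °C
Reagents that add atoms: none
Why: Acetate frees the ammonium enolate, which eliminates dimethylamine to the exo-methylene trione, and the free ring carbon of the phloroglucinol adds to it in an intermolecular Michael addition and rearomatises, forming the bridge C–C bond without touching the quaternary (S) centre.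

**Compound list**
1 | 2,4-dimethoxytoluene | Cc1ccc(OC)cc1OC | starting material
2 | 2,6-dimethoxy-3-methylphenyllithium | [Li]c1c(OC)ccc(C)c1OC | intermediate (not isolated)
3 | methyl 2,6-dimethoxy-3-methylbenzoate | COC(=O)c1c(OC)ccc(C)c1OC | intermediate
4 | potassium (2,6-dimethoxy-3-methylcyclohexa-2,5-dien-1-ylidene)(methoxy)methanolate | COC([O-])=C1C(OC)=C(C)CC=C1OC.[K+] | intermediate (not isolated)
5 | rac-methyl 2,6-dimethoxy-3-methyl-1-(prop-2-en-1-yl)cyclohexa-2,5-diene-1-carboxylate | COC(=O)C1(CC=C)C(OC)=C(C)CC=C1OC (racemate) | intermediate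
6 | rac-[2,6-dimethoxy-3-methyl-1-(prop-2-en-1-yl)cyclohexa-2,5-dien-1-yl]methanol | OCC1(CC=C)C(OC)=C(C)CC=C1OC (racemate) | intermediate
7 | rac-2,6-dimethoxy-3-methyl-1-(prop-2-en-1-yl)cyclohexa-2,5-diene-1-carbaldehyde | O=CC1(CC=C)C(OC)=C(C)CC=C1OC (racemate) | intermediate
8 | rac-1-[2,6-dimethoxy-3-methyl-1-(prop-2-en-1-yl)cyclohexa-2,5-dien-1-yl]-2-methylpropan-1-ol, both carbinol epimers | CC(C)C(O)C1(CC=C)C(OC)=C(C)CC=C1OC (racemic epimer mixture) | intermediate
9 | rac-1-[2,6-dimethoxy-3-methyl-1-(prop-2-en-1-yl)cyclohexa-2,5-dien-1-yl]-2-methylpropan-1-one | CC(C)C(=O)C1(CC=C)C(OC)=C(C)CC=C1OC (racemate) | intermediate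
10 | rac-3,5-dimethoxy-2-methyl-4-(2-methylpropanoyl)-4-(prop-2-en-1-yl)cyclohexa-2,5-dien-1-one | CC(C)C(=O)C1(CC=C)C(OC)=C(C)C(=O)C=C1OC (racemate) | intermediate
11 | (4R)-3,5-dimethoxy-2-methyl-4-(2-methylpropanoyl)-4-(prop-2-en-1-yl)cyclohexa-2,5-dien-1-one | C1=C(OC)[C@@](CC=C)(C(=O)C(C)C)C(OC)=C(C)C1=O | intermediate
12 | (4R)-3,5-dihydroxy-2-methyl-4-(2-methylpropanoyl)-4-(prop-2-en-1-yl)cyclohexa-2,5-dien-1-one | C1=C(O)[C@@](CC=C)(C(=O)C(C)C)C(O)=C(C)C1=O | intermediate
13 | (4R)-3,5-dihydroxy-2-methyl-4-(3-methylbut-2-en-1-yl)-4-(2-methylpropanoyl)cyclohexa-2,5-dien-1-one | C1=C(O)[C@@](CC=C(C)C)(C(=O)C(C)C)C(O)=C(C)C1=O | intermediate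
14 | (4S)-2-[(dimethylamino)methyl]-3,5-dihydroxy-6-methyl-4-(3-methylbut-2-en-1-yl)-4-(2-methylpropanoyl)cyclohexa-2,5-dien-1-one hydroiodide | C[NH+](C)CC1=C(O)[C@@](CC=C(C)C)(C(=O)C(C)C)C(O)=C(C)C1=O.[I-] | intermediate
15 | phloroglucinol (benzene-1,3,5-triol) | Oc1cc(O)cc(O)c1 | starting material
16 | 2-methyl-1-(2,4,6-trihydroxyphenyl)propan-1-one | CC(C)C(=O)c1c(O)cc(O)cc1O | intermediate
17 | 2-methyl-1-[2,4,6-trihydroxy-3-(3-methylbut-2-en-1-yl)phenyl]propan-1-one | CC(C)=CCc1c(O)cc(O)c(C(=O)C(C)C)c1O | intermediate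
18 | (6R)-5-hydroxy-4-methyl-2-methylidene-6-(3-methylbut-2-en-1-yl)-6-(2-methylpropanoyl)cyclohex-4-ene-1,3-dione | C=C1C(=O)[C@@](CC=C(C)C)(C(=O)C(C)C)C(O)=C(C)C1=O | intermediate (not isolated)
19 | (4S)-3,5-dihydroxy-6-methyl-4-(3-methylbut-2-en-1-yl)-4-(2-methylpropanoyl)-2-{[2,4,6-trihydroxy-3-(3-methylbut-2-en-1-yl)-5-(2-methylpropanoyl)phenyl]methyl}cyclohexa-2,5-dien-1-one | CC(C)=CCc1c(O)c(CC2=C(O)[C@@](CC=C(C)C)(C(=O)C(C)C)C(O)=C(C)C2=O)c(O)c(C(=O)C(C)C)c1O | target

**Totals and risks**
Total number of steps: 14. Longest linear sequence: 12 steps (steps 1–11 and 14); steps 12–13 make the second fragment.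

The three steps most likely to fail:

Step 7 (bis-allylic oxidation of 9). The ring radical may expel the allyl group and aromatise, or the enol ethers may be over-oxidised. The fallback sets out from ester 5 and comes back at 10; it moves the oxidation ahead of the acyl installation, onto the 1-alkyl-1-alkoxycarbonyl-cyclohexa-2,5-diene class for which this oxidation is best established. Oxidation of 5 with (C5H5NH)2Cr2O7/t-BuOOH gives rac-methyl 2,6-dimethoxy-3-methyl-4-oxo-1-(prop-2-en-1-yl)cyclohexa-2,5-diene-1-carboxylate F3. LiAlH4 in Et2O reduces both the ester and the ring carbonyl to rac-4-(hydroxymethyl)-3,5-dimethoxy-2-methyl-4-(prop-2-en-1-yl)cyclohexa-2,5-dien-1-ol F4, which is kept basic. Dess–Martin periodinane with pyridine re-oxidises both alcohols to rac-2,6-dimethoxy-3-methyl-4-oxo-1-(prop-2-en-1-yl)cyclohexa-2,5-diene-1-carbaldehyde F5. One equivalent of i-PrMgCl/CeCl3 at −78 °C adds only to the aldehyde, the ring carbonyl being a doubly vinylogous carbonate, and gives rac-4-(1-hydroxy-2-methylpropyl)-3,5-dimethoxy-2-methyl-4-(prop-2-en-1-yl)cyclohexa-2,5-dien-1-one F6. A last Dess–Martin oxidation gives 10.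

Step 14 (Mannich-base elimination and Michael coupling). The exo-methylene trione 18 may dimerise or re-add dimethylamine faster than the phenol traps it. The fallback reverses the roles of the partners; it sets out from 17 and 13 and comes back at 19. Compound 17 is treated with [Me2N=CH2]I in CH2Cl2 and washed with aq NaHCO3 to give 1-{3-[(dimethylamino)methyl]-2,4,6-trihydroxy-5-(3-methylbut-2-en-1-yl)phenyl}-2-methylpropan-1-one F7. Heating F7 with 13 in 1,4-dioxane at 80 °C releases dimethylamine and the ortho-quinone methide 3,5-dihydroxy-6-methylidene-2-(3-methylbut-2-en-1-yl)-4-(2-methylpropanoyl)cyclohexa-2,4-dien-1-one F8 (not isolated). The enol carbon of 13 adds to F8 in a Michael addition to give 19.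

Step 2 (Birch reductive allylation of 3). Reduction of the hindered, electron-rich benzoate may be incomplete or methoxide may be lost. The fallback builds the quaternary carbon by stepwise alkylation of a Birch-derived bis-enol ether instead; it sets out from 1 and comes back at 8, so steps 1–5 are bypassed. Reduction of 1 with Li, NH3(l) and t-BuOH gives 1,5-dimethoxy-2-methylcyclohexa-1,4-diene F1. Deprotonation of the CH2 between the two methoxy-bearing carbons (t-BuLi, THF, −78 °C) and allyl bromide give rac-1,5-dimethoxy-2-methyl-6-(prop-2-en-1-yl)cyclohexa-1,4-diene F2. A second deprotonation at the same carbon (t-BuLi), transmetalation with CeCl3 and addition to isobutyraldehyde give carbinol 8.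

**Further compounds**
F1 | step 2 | 1,5-dimethoxy-2-methylcyclohexa-1,4-diene | COC1=C(C)CC=C(OC)C1
F2 | step 2 | rac-1,5-dimethoxy-2-methyl-6-(prop-2-en-1-yl)cyclohexa-1,4-diene | COC1=C(C)CC=C(OC)C1CC=C
F3 | step 7 | rac-methyl 2,6-dimethoxy-3-methyl-4-oxo-1-(prop-2-en-1-yl)cyclohexa-2,5-diene-1-carboxylate | COC(=O)C1(CC=C)C(OC)=C(C)C(=O)C=C1OC
F4 | step 7 | rac-4-(hydroxymethyl)-3,5-dimethoxy-2-methyl-4-(prop-2-en-1-yl)cyclohexa-2,5-dien-1-ol | OCC1(CC=C)C(OC)=C(C)C(O)C=C1OC
F5 | step 7 | rac-2,6-dimethoxy-3-methyl-4-oxo-1-(prop-2-en-1-yl)cyclohexa-2,5-diene-1-carbaldehyde | O=CC1(CC=C)C(OC)=C(C)C(=O)C=C1OC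
F6 | step 7 | rac-4-(1-hydroxy-2-methylpropyl)-3,5-dimethoxy-2-methyl-4-(prop-2-en-1-yl)cyclohexa-2,5-dien-1-one | CC(C)C(O)C1(CC=C)C(OC)=C(C)C(=O)C=C1OC
F7 | step 14 | 1-{3-[(dimethylamino)methyl]-2,4,6-trihydroxy-5-(3-methylbut-2-en-1-yl)phenyl}-2-methylpropan-1-one | CN(C)Cc1c(O)c(CC=C(C)C)c(O)c(C(=O)C(C)C)c1O
F8 | step 14 | 3,5-dihydroxy-6-methylidene-2-(3-methylbut-2-en-1-yl)-4-(2-methylpropanoyl)cyclohexa-2,4-dien-1-one | C=C1C(=O)C(CC=C(C)C)=C(O)C(C(=O)C(C)C)=C1O
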